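**Retrosynthetic overview**
1. Target 32 ⇐ enone 29: the C3 and C2 hydroxyls are introduced last (α′-hydroxylation, then hydroxyl-directed reduction of the C2 ketone), so no protecting groups are needed.
2. Eleven-membered ring (formed last of the three) ⇐ C8–C9 nickel/chromium-mediated coupling of enol triflate and aldehyde in 27.
3. Six-membered ring (formed second, key step) ⇐ C15–C16 by 6-exo cyclisation of the C15 vinyl radical of the tetrasubstituted iodoenone 22 onto the acetylcyclopentene; this sets C16 and C7.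
4. 22 ⇐ ynone 18 + aldehyde 5: C1–C14 by an asymmetric iodo-aldol coupling that also installs the vinyl iodide.
5. Cyclopentane (present from the start): 18 from 3-methoxycyclopentenone (C4 by Cu-catalysed Me3Al addition); 5 from methyl crotonate (C12 by Cu-catalysed Grignard addition).

Assumption: atom labels follow trinervitane numbering — six-membered ring C1–C2–C3–C4–C16–C15, cyclopentane C4–C5–C6–C7–C16, eleven-membered ring C1–C15–C16–C7–C8–C9–C10–C11–C12–C13–C14, C17 on C15, C18 on C4, C19 = exocyclic CH2 on C8, C20 on C12; "β face" means the face of the C18 methyl.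

**Step 1**
Reactants: 1 methyl (E)-but-2-enoate; 2 but-3-en-1-ylmagnesium bromide
Product: 3 methyl (S)-3-methylhept-6-enoate
Conditions: CuI (2 mol %), Tol-BINAP (3 mol %, the antipode that gives 3S), t-BuOMe, −40 °C; aq NH4Cl
Reagents that add atoms: none
Why: Copper-catalysed asymmetric conjugate addition of a Grignard reagent to an α,β-unsaturated ester; the chiral bisphosphine–copper complex delivers the butenyl group to one face of the crotonate and sets C12 (S).

**Step 2**
Reactants: 3 methyl (S)-3-methylhept-6-enoate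
Product: 5 (S)-3-methylhept-6-enal, via aluminium hemiacetal 4 (not isolated)
Conditions: i-Bu2AlH (1.05 equiv), CH2Cl2, −78 °C; MeOH, aq Rochelle salt
Reagents that add atoms: none
Why: Partial ester reduction with DIBAL-H; the tetrahedral aluminium hemiacetal 4 persists at −78 °C and releases the aldehyde only on work-up, and C12 is not touched.

**Step 3**
Reactants: 6 3-methoxycyclopent-2-en-1-one; 7 N-methoxy-N-methylacetamide
Product: 10 N-methoxy-N-methyl-2-(3-oxocyclopent-1-en-1-yl)acetamide, via lithium amide enolate 8 (not isolated), via lithium alkoxide adduct 9 (not isolated)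
Conditions: LDA (1.1 equiv), THF, −78 °C; add 6, −78 → −20 °C; then 1 M HCl, 0 °C → rt
Reagents that add atoms: water (O)
Why: Stork–Danheiser alkylative carbonyl transposition; enolate 8 adds 1,2 to the vinylogous ester and acid converts adduct 9 (loss of methanol) into the 3-substituted cyclopentenone that carries the future C3–C2 unit.

**Step 4**
Reactants: 10 N-methoxy-N-methyl-2-(3-oxocyclopent-1-en-1-yl)acetamide
Product: 13 (R)-3-{2-[methoxy(methyl)amino]-2-oxoethyl}-3-methylcyclopent-1-en-1-yl trifluoromethanesulfonate, via dimethylaluminium enolate 11 (not isolated), via lithium aluminate enolate 12 (not isolated)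
Conditions: Cu(OTf)2 (5 mol %), binaphthol-derived phosphoramidite (10 mol %, the antipode that gives R), Me3Al (1.5 equiv), Et2O, −30 °C; then MeLi (1.5 equiv), −78 °C; PhNTf2, −78 → 0 °C
Reagents that add atoms: trimethylaluminium (C[Al](C)C); N-phenylbis(trifluoromethanesulfonimide) (O=S(=O)(N(c1ccccc1)S(=O)(=O)C(F)(F)F)C(F)(F)F)
Why: Copper-catalysed asymmetric conjugate addition of Me3Al to a β-substituted cyclopentenone creates the C4 quaternary centre under ligand control, and O-triflation of the regiodefined enolate (activated as the ate complex 12, which forms faster than MeLi can attack the Weinreb amide) fixes the double bond between the future C16 and C7.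

**Step 5**
Reactants: 13 the enol triflate; 14 butyl vinyl ether
Product: 15 (R)-2-[3-(1-butoxyethenyl)-1-methylcyclopent-2-en-1-yl]-N-methoxy-N-methylacetamide
Conditions: Pd(OAc)2 (3 mol %), 1,3-bis(diphenylphosphino)propane (6 mol %), Et3N (2 equiv), DMF, 60 °C
Reagents that add atoms: none
Why: Heck reaction of an enol triflate with an electron-rich vinyl ether; the triflate/bidentate-phosphine (cationic palladium) pathway gives α-vinylation only, so the 2-butoxydiene is a masked C7 acetyl group (C8, C19) and C4 is untouched.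

**Step 6**
Reactants: 15 the butoxydiene amide; 16 prop-1-yn-1-ylmagnesium bromide
Product: 18 (R)-1-(3-acetyl-1-methylcyclopent-2-en-1-yl)pent-3-yn-2-one, via magnesium chelate 17 (not isolated)
Conditions: 16 (1.3 equiv), THF, −40 → 0 °C; then 1 M HCl, THF, 0 °C → rt
Reagents that add atoms: water (O)
Why: Weinreb ketone synthesis; the five-membered chelate 17 stops the addition after one propynyl group (C1, C15, C17), and the acidic work-up releases the ynone and hydrolyses the enol ether to the methyl ketone.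

**Step 7**
Reactants: 18 the ynone; 5 (S)-3-methylhept-6-enal
Product: 21 (Z)-1-[(R)-3-acetyl-1-methylcyclopent-2-en-1-yl]-3-[(1S,3S)-1-hydroxy-3-methylhept-6-en-1-yl]-4-iodopent-3-en-2-one, via silyl iodoallenolate 19 (not isolated), via trimethylsilyl ether 20 (not isolated)
Conditions: diphenylprolinol-derived B-(o-tolyl)oxazaborolidinium bistriflimide (20 mol %, the antipode that gives 14S), Me3SiI (1.3 equiv), CH2Cl2, −78 °C; then 1 M HCl
Reagents that add atoms: iodotrimethylsilane (C[Si](C)(C)I)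
Why: Proposed new method: catalytic asymmetric iodo-aldol (β-iodo Morita–Baylis–Hillman) coupling extended to a β-methyl ynone — TMSI adds 1,4 to the ynone to give allenolate 19, whose α-carbon (C1) attacks aldehyde 5 bound to the chiral oxazaborolidinium ion (closest known reaction: the same three-component coupling with propiolates and terminal ynones), which forms C1–C14, sets C14 (S) by catalyst control and installs the C15 vinyl iodide, while the neopentyl enone terminus C16 is too hindered to take up iodide.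

**Step 8**
Reactants: 21 the iodo-aldol adduct
Product: 22 the C14 acetate of 21, (Z)-1-[(R)-3-acetyl-1-methylcyclopent-2-en-1-yl]-3-[(1S,3S)-1-acetoxy-3-methylhept-6-en-1-yl]-4-iodopent-3-en-2-one
Conditions: Ac2O, pyridine, DMAP (cat), CH2Cl2, 0 °C
Reagents that add atoms: acetic anhydride (CC(=O)OC(C)=O)
Why: Acylation of the secondary alcohol installs the final C14 acetate early, and it also removes the O–H from the vicinity of the radical generated next.

**Step 9**
Reactants: 22 the acetoxy vinyl iodide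
Product: 23 (1S,3S)-1-[(1R,3aR,7aR)-1-acetyl-3a,7-dimethyl-5-oxo-2,3,3a,4,5,7a-hexahydro-1H-inden-6-yl]-3-methylhept-6-en-1-yl acetate
Conditions: Bu3SnH (1.3 equiv) and AIBN (0.2 equiv) added over 6 h, PhH, 80 °C, 5 mM
Reagents that add atoms: none
Why: Key step, 6-exo-trig vinyl radical cyclisation by the tin hydride method: the σ-radical at C15 inverts fast (iodide geometry is irrelevant) and adds to C16, the β-carbon of the acetylcyclopentene, forming C15–C16 and the cyclohexenone with its tetrasubstituted C1=C15 bond; the short tether from C4 allows only cis ring fusion (C16–H cis to C18), and the C7 α-keto radical takes hydrogen from Bu3SnH on the open convex face, which puts the acetyl group on the concave face as the target requires.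

**Step 10**
Reactants: 23 the bicyclic diketone
Product: 25 (1S,3S)-3-methyl-1-[(1R,3aR,7aR)-3a,7-dimethyl-5-oxo-1-(1-{[(trifluoromethyl)sulfonyl]oxy}ethenyl)-2,3,3a,4,5,7a-hexahydro-1H-inden-6-yl]hept-6-en-1-yl acetate, via potassium enolate 24 (not isolated)
Conditions: KHMDS (1.05 equiv), THF, −78 °C, 15 min; Comins' reagent (1.2 equiv), −78 °C
Reagents that add atoms: N-(5-chloropyridin-2-yl)bis(trifluoromethanesulfonimide) (O=S(=O)(N(c1ccc(Cl)cn1)S(=O)(=O)C(F)(F)F)C(F)(F)F)
Why: Kinetic enolate formation and O-triflation; the base removes a proton from the unhindered acetyl CH3 (C19) in preference to the hindered C3–H2 next to the quaternary C4 or the C7 methine, so C7 is not epimerised and the C8=C19 enol triflate results.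

**Step 11**
Reactants: 25 the enol triflate
Product: 27 (1S,3S)-3-methyl-6-oxo-1-[(1R,3aR,7aR)-3a,7-dimethyl-5-oxo-1-(1-{[(trifluoromethyl)sulfonyl]oxy}ethenyl)-2,3,3a,4,5,7a-hexahydro-1H-inden-6-yl]hexyl acetate, via ozonide 26 (not isolated)
Conditions: O3 (1.0 equiv, followed by TLC), CH2Cl2, −78 °C; then PPh3, −78 °C → rt
Reagents that add atoms: ozone ([O-][O+]=O)
Why: Ozonolysis (Criegee) is selective for the electron-rich monosubstituted alkene over the electron-poor enone and enol triflate double bonds, and it unmasks the C9 aldehyde.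

**Step 12**
Reactants: 27 the aldehyde enol triflate
Product: 28 (4R,7R,9R,12S,14S,16R)-9-hydroxy-2-oxotrinervita-1(15),8(19)-dien-14-yl acetate
Conditions: CrCl2 (6 equiv), Kishi-type chiral oxazoline–sulfonamide ligand (6.6 equiv, the antipode that gives 9R), Et3N (6.6 equiv), NiCl2 (0.3 equiv), THF/MeCN, rt; 27 added over 10 h to 2 mM
Reagents that add atoms: none
Why: Nozaki–Hiyama–Kishi macrocyclisation: zerovalent nickel inserts into the enol triflate, the alkenyl group passes to chromium and adds to the aldehyde (ketones are left alone), closing the eleven-membered ring and giving the C8(=C19H2)–C9(OH) unit directly; the chiral chromium complex selects the aldehyde face that gives C9 (R).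

**Step 13**
Reactants: 28 the macrocyclic allylic alcohol
Product: 29 (4R,7R,9R,12S,14S,16R)-2-oxotrinervita-1(15),8(19)-diene-9,14-diyl diacetate
Conditions: Ac2O, pyridine, DMAP (cat), CH2Cl2, rt
Reagents that add atoms: acetic anhydride (CC(=O)OC(C)=O)
Why: Acylation of the C9 alcohol completes the diacetate before the free diol is made, so the four oxygens never need to be told apart.

**Step 14**
Reactants: 29 the diacetoxy enone
Product: 31 (3R,4S,7R,9R,12S,14S,16S)-3-hydroxy-2-oxotrinervita-1(15),8(19)-diene-9,14-diyl diacetate, via sodium dienolate 30 (not isolated)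
Conditions: NaHMDS (1.1 equiv), THF, −78 °C; 2-(benzenesulfonyl)-3-phenyloxaziridine (1.3 equiv), −78 °C; AcOH
Reagents that add atoms: 2-(benzenesulfonyl)-3-phenyloxaziridine (O=S(=O)(N1OC1c1ccccc1)c1ccccc1)
Why: Davis oxidation of the kinetic α′-enolate (C3–H2 is removed faster than acetate or γ-protons at −78 °C); oxygen is delivered to the β face because the other face of C3 is screened by the syn-axial C16–C7 bond of the cis-fused cyclopentane and by the macrocyclic bridge, and the resulting equatorial, hydrogen-bonded ketol (OH cis to C18, C3 R) is also the more stable epimer.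

**Step 15**
Reactants: 31 the α′-hydroxy enone
Product: 32 (2R,3R,4S,7R,9R,12S,14S,16S)-2,3-dihydroxytrinervita-1(15),8(19)-diene-9,14-diyl diacetate (target)
Conditions: Me4NBH(OAc)3 (5 equiv), MeCN/AcOH (1:1), −30 °C
Reagents that add atoms: none
Why: Hydroxyl-directed reduction (Saksena–Evans): the C3 hydroxyl binds boron and delivers hydride to the carbonyl face syn to itself, so the new C2 hydroxyl is trans to the C3 hydroxyl (C2 R), and the reagent gives only 1,2-reduction and spares the acetates and both alkenes.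

**Compound list**
1 | methyl (E)-but-2-enoate | C/C=C/C(=O)OC | starting material
2 | but-3-en-1-ylmagnesium bromide | C=CCC[Mg]Br | starting material
3 | methyl (S)-3-methylhept-6-enoate | C=CCC[C@H](C)CC(=O)OC | intermediate
4 | diisobutylaluminium hemiacetal of 3 | C=CCC[C@H](C)CC(OC)O[Al](CC(C)C)CC(C)C | intermediate
5 | (S)-3-methylhept-6-enal | C=CCC[C@H](C)CC=O | intermediate
6 | 3-methoxycyclopent-2-en-1-one | COC1=CC(=O)CC1 | starting material
7 | N-methoxy-N-methylacetamide | CC(=O)N(C)OC | starting material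
8 | lithium enolate of 7 | [Li+].[O-]C(=C)N(C)OC | intermediate
9 | lithium 3-methoxy-1-{2-[methoxy(methyl)amino]-2-oxoethyl}cyclopent-2-en-1-olate (racemic) | [Li+].[O-]C1(CC(=O)N(C)OC)C=C(OC)CC1 | intermediate
10 | N-methoxy-N-methyl-2-(3-oxocyclopent-1-en-1-yl)acetamide | CON(C)C(=O)CC1=CC(=O)CC1 | intermediate
11 | (R)-dimethylaluminium enolate from Me addition to 10 | CON(C)C(=O)C[C@]1(C)C=C(O[Al](C)C)CC1 | intermediate
12 | lithium trimethylaluminate enolate from 11 | [Li+].CON(C)C(=O)C[C@]1(C)C=C(O[Al-](C)(C)C)CC1 | intermediate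
13 | (R)-3-{2-[methoxy(methyl)amino]-2-oxoethyl}-3-methylcyclopent-1-en-1-yl trifluoromethanesulfonate | CON(C)C(=O)C[C@]1(C)C=C(OS(=O)(=O)C(F)(F)F)CC1 | intermediate
14 | butyl vinyl ether | C=COCCCC | starting material
15 | (R)-2-[3-(1-butoxyethenyl)-1-methylcyclopent-2-en-1-yl]-N-methoxy-N-methylacetamide | CON(C)C(=O)C[C@]1(C)C=C(C(=C)OCCCC)CC1 | intermediate
16 | prop-1-yn-1-ylmagnesium bromide | CC#C[Mg]Br | starting material
17 | bromomagnesium N,O-chelated adduct of 15 and 16 | CC#CC(O[Mg]Br)(N(C)OC)C[C@]1(C)C=C(C(=C)OCCCC)CC1 | intermediate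
18 | (R)-1-(3-acetyl-1-methylcyclopent-2-en-1-yl)pent-3-yn-2-one | CC#CC(=O)C[C@]1(C)C=C(C(C)=O)CC1 | intermediate
19 | (R)-1-{3-[4-iodo-2-(trimethylsilyloxy)penta-2,3-dien-1-yl]-3-methylcyclopent-1-en-1-yl}ethan-1-one | CC(I)=C=C(O[Si](C)(C)C)C[C@]1(C)C=C(C(C)=O)CC1 | intermediate
20 | C14 trimethylsilyl ether of 21 | C=CCC[C@H](C)C[C@H](O[Si](C)(C)C)/C(=C(\C)I)C(=O)C[C@]1(C)C=C(C(C)=O)CC1 | intermediate
21 | (Z)-1-[(R)-3-acetyl-1-methylcyclopent-2-en-1-yl]-3-[(1S,3S)-1-hydroxy-3-methylhept-6-en-1-yl]-4-iodopent-3-en-2-one | C=CCC[C@H](C)C[C@H](O)/C(=C(\C)I)C(=O)C[C@]1(C)C=C(C(C)=O)CC1 | intermediate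
22 | (Z)-1-[(R)-3-acetyl-1-methylcyclopent-2-en-1-yl]-3-[(1S,3S)-1-acetoxy-3-methylhept-6-en-1-yl]-4-iodopent-3-en-2-one | C=CCC[C@H](C)C[C@H](OC(C)=O)/C(=C(\C)I)C(=O)C[C@]1(C)C=C(C(C)=O)CC1 | intermediate
23 | (1S,3S)-1-[(1R,3aR,7aR)-1-acetyl-3a,7-dimethyl-5-oxo-2,3,3a,4,5,7a-hexahydro-1H-inden-6-yl]-3-methylhept-6-en-1-yl acetate | C=CCC[C@H](C)C[C@H](OC(C)=O)C2=C(C)[C@@H]3[C@H](C(C)=O)CC[C@]3(C)CC2=O | intermediate
24 | potassium enolate of the acetyl group of 23 | [K+].C=CCC[C@H](C)C[C@H](OC(C)=O)C2=C(C)[C@@H]3[C@H](C(=C)[O-])CC[C@]3(C)CC2=O | intermediate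
25 | (1S,3S)-3-methyl-1-[(1R,3aR,7aR)-3a,7-dimethyl-5-oxo-1-(1-{[(trifluoromethyl)sulfonyl]oxy}ethenyl)-2,3,3a,4,5,7a-hexahydro-1H-inden-6-yl]hept-6-en-1-yl acetate | C=CCC[C@H](C)C[C@H](OC(C)=O)C2=C(C)[C@@H]3[C@H](C(=C)OS(=O)(=O)C(F)(F)F)CC[C@]3(C)CC2=O | intermediate
26 | 1,2,4-trioxolane (ozonide) of the terminal alkene of 25 | C1OC(OO1)CC[C@H](C)C[C@H](OC(C)=O)C2=C(C)[C@@H]3[C@H](C(=C)OS(=O)(=O)C(F)(F)F)CC[C@]3(C)CC2=O | intermediate
27 | (1S,3S)-3-methyl-6-oxo-1-[(1R,3aR,7aR)-3a,7-dimethyl-5-oxo-1-(1-{[(trifluoromethyl)sulfonyl]oxy}ethenyl)-2,3,3a,4,5,7a-hexahydro-1H-inden-6-yl]hexyl acetate | O=CCC[C@H](C)C[C@H](OC(C)=O)C2=C(C)[C@@H]3[C@H](C(=C)OS(=O)(=O)C(F)(F)F)CC[C@]3(C)CC2=O | intermediate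
28 | (4R,7R,9R,12S,14S,16R)-9-hydroxy-2-oxotrinervita-1(15),8(19)-dien-14-yl acetate | C=C1[C@H](O)CC[C@H](C)C[C@H](OC(C)=O)C2=C(C)[C@@H]3[C@H]1CC[C@]3(C)CC2=O | intermediate
29 | (4R,7R,9R,12S,14S,16R)-2-oxotrinervita-1(15),8(19)-diene-9,14-diyl diacetate | C=C1[C@H](OC(C)=O)CC[C@H](C)C[C@H](OC(C)=O)C2=C(C)[C@@H]3[C@H]1CC[C@]3(C)CC2=O | intermediate
30 | sodium C2–C3 dienolate of 29 | [Na+].C=C1[C@H](OC(C)=O)CC[C@H](C)C[C@H](OC(C)=O)C2=C(C)[C@@H]3[C@H]1CC[C@]3(C)C=C2[O-] | intermediate
31 | (3R,4S,7R,9R,12S,14S,16S)-3-hydroxy-2-oxotrinervita-1(15),8(19)-diene-9,14-diyl diacetate | C=C1[C@H](OC(C)=O)CC[C@H](C)C[C@H](OC(C)=O)C2=C(C)[C@@H]3[C@H]1CC[C@]3(C)[C@@H](O)C2=O | intermediate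
32 | (2R,3R,4S,7R,9R,12S,14S,16S)-2,3-dihydroxytrinervita-1(15),8(19)-diene-9,14-diyl diacetate | C=C1[C@H](OC(C)=O)CC[C@H](C)C[C@H](OC(C)=O)C2=C(C)[C@@H]3[C@H]1CC[C@]3(C)[C@@H](O)[C@@H]2O | target

**Step count**
Total: 15 steps. Longest linear sequence: 13 steps (steps 3–15, from 6 and 7 to 32); steps 1–2 make aldehyde 5, which joins at step 7.

**Three steps most likely to fail**

Step 7 (iodo-aldol on a β-methyl ynone; reactivity and selectivity at C14 are beyond the tested scope). The fallback sets out from 18 and comes back at 23; it closes the six-membered ring before the side chain is attached. Ynone 18 with NaI/AcOH gives (R,Z)-1-(3-acetyl-1-methylcyclopent-2-en-1-yl)-4-iodopent-3-en-2-one F1. The same tin hydride 6-exo vinyl radical cyclisation converts it into (1R,3aR,7aR)-1-acetyl-3a,7-dimethyl-1,2,3,3a,4,7a-hexahydro-5H-inden-5-one F2. I2/pyridine iodinates the enone α-carbon to give (1R,3aR,7aR)-1-acetyl-6-iodo-3a,7-dimethyl-1,2,3,3a,4,7a-hexahydro-5H-inden-5-one F3. A nickel/chromium coupling of F3 with aldehyde 5 under a chiral sulfonamide ligand sets C14 and gives (1R,3aR,7aR)-1-acetyl-6-[(1S,3S)-1-hydroxy-3-methylhept-6-en-1-yl]-3a,7-dimethyl-1,2,3,3a,4,7a-hexahydro-5H-inden-5-one F4. Acetylation (Ac2O, pyridine) then rejoins the route at 23.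

Step 9 (the vinyl radical can be lost to 1,5-hydrogen transfer from C13 or C3, or to direct reduction, and hydrogen delivery at C7 may not be fully face-selective).

Step 12 (eleven-membered ring closure; the configuration at C9 depends on ligand control inside a macrocyclic transition state, and attack of the alkenylchromium on the C2 ketone is a possible side path). The fallback sets out from 28, taken as the mixture of C9 epimers, and comes back at 28. Dess–Martin periodinane oxidises the allylic alcohol to (4R,7R,12S,14S,16R)-2,9-dioxotrinervita-1(15),8(19)-dien-14-yl acetate F5. Corey–Bakshi–Shibata reduction (oxazaborolidine antipode for 9R, catecholborane, −78 °C) of the unhindered α-methylene ketone, which reacts ahead of the hindered C2 enone, then returns 28 as the 9R alcohol.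

**Further compounds**
F1 | step 7 | (R,Z)-1-(3-acetyl-1-methylcyclopent-2-en-1-yl)-4-iodopent-3-en-2-one | C/C(I)=C/C(=O)C[C@]1(C)C=C(C(C)=O)CC1
F2 | step 7 | (1R,3aR,7aR)-1-acetyl-3a,7-dimethyl-1,2,3,3a,4,7a-hexahydro-5H-inden-5-one | C1=C(C)[C@@H]2[C@H](C(C)=O)CC[C@]2(C)CC1=O
F3 | step 7 | (1R,3aR,7aR)-1-acetyl-6-iodo-3a,7-dimethyl-1,2,3,3a,4,7a-hexahydro-5H-inden-5-one | IC1=C(C)[C@@H]2[C@H](C(C)=O)CC[C@]2(C)CC1=O
F4 | step 7 | (1R,3aR,7aR)-1-acetyl-6-[(1S,3S)-1-hydroxy-3-methylhept-6-en-1-yl]-3a,7-dimethyl-1,2,3,3a,4,7a-hexahydro-5H-inden-5-one | C=CCC[C@H](C)C[C@H](O)C2=C(C)[C@@H]3[C@H](C(C)=O)CC[C@]3(C)CC2=O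
F5 | step 12 | (4R,7R,12S,14S,16R)-2,9-dioxotrinervita-1(15),8(19)-dien-14-yl acetate | C=C1C(=O)CC[C@H](C)C[C@H](OC(C)=O)C2=C(C)[C@@H]3[C@H]1CC[C@]3(C)CC2=O
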